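**Plan**

1. Numbering used throughout: C1 (CH–OAc), C2 (CH2), C3 (C(OH)i-Pr), C4 (ring-fusion CH), C5 (CH–O-aroyl), C6=C7(Me), C8 (C=O), C9 (CH2), C10 (C–Me); cyclopentane = C10–C1–C2–C3–C4, cycloheptenone = C4–C5–C6–C7–C8–C9–C10.
2. Retrosynthetic cuts: aryl ester and acetate; C6=C7 (ring-closing metathesis) and C7–C8 (2-propenyl addition to a C8 aldehyde); C3–C4 (ketyl–olefin ring closure); C2–C3 (dithiane + epoxide); C10–CH3 and C10–C9 (lactone dianion alkylations).
3. Enabling feature: the C1 oxygen and C5 are cis on the cyclopentane (1,3 across C10) and C6 follows C5, so O1–C6(=O)–C5=C4–C10–C1 can be a temporary α,β-unsaturated δ-lactone in which C4 is the electrophilic β-carbon and the C3 ketone hangs two atoms from C1.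
4. Forward order: lactone precursor → cyclopentane (SmI2 closure of C3–C4 across the lactone, bridged bicycle) → C5 oxygen via the lactone enolate → lactone carbon C6 and the allyl group become the two alkenes → seven-membered ring last (trans-fused) → esters.
5. Stereochemistry: C1 from (S)-3-hydroxy-γ-butyrolactone (inverted once on epoxide formation); C10 from two alkylations anti to the alkoxide; C4 from the lactone tether; C3 from the anti ketyl transition state; C5 from exo attack on the bicyclic lactone enolate.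

Key step: step 9

Remark: β is the cyclopentane face carrying the C10 methyl group and α the opposite face. The C8 carbinol of 18–21 and the lactol carbon of 19 are epimer mixtures that converge later.

**Route**

Step 1
Reactants: 1 isobutyraldehyde; 2 propane-1,3-dithiol
Product: 3 2-isopropyl-1,3-dithiane
Conditions: BF3·OEt2 (cat.), CH2Cl2, 0 °C to rt
Reagents that add atoms: none
Why: Lewis-acid-catalysed dithioacetalisation of an aldehyde gives the masked isobutyryl anion (Corey–Seebach reagent); no stereocentre is formed.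

Step 2
Reactants: 4 (S)-3-hydroxy-γ-butyrolactone
Product: 5 (3S,4S)-3-allyl-4-hydroxydihydrofuran-2(3H)-one
Conditions: LiN(i-Pr)2 (2.2 equiv), allyl bromide, THF/DMPU, −78 to −40 °C
Reagents that add atoms: allyl bromide, C=CCBr
Why: Fráter–Seebach alkylation of the β-hydroxy lactone dianion should put the allyl group trans to the hydroxyl, because the electrophile enters the enolate face opposite the lithium alkoxide.

Step 3
Reactants: 5 (3S,4S)-3-allyl-4-hydroxydihydrofuran-2(3H)-one
Product: 6 (3R,4S)-3-allyl-4-hydroxy-3-methyldihydrofuran-2(3H)-one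
Conditions: LiN(i-Pr)2 (2.3 equiv), MeI, THF/DMPU, −78 to −30 °C
Reagents that add atoms: iodomethane, CI
Why: A second Fráter–Seebach alkylation again occurs anti to the alkoxide, so the methyl group ends trans and the allyl group cis to the hydroxyl, which fixes the quaternary centre C10 relative to C1.

Step 4
Reactants: 6 (3R,4S)-3-allyl-4-hydroxy-3-methyldihydrofuran-2(3H)-one
Product: 8 methyl (R)-2-methyl-2-[(R)-oxiran-2-yl]pent-4-enoate, via mesylate 7 (not isolated)
Conditions: MsCl, Et3N, CH2Cl2, 0 °C; then NaOMe, MeOH, 0 °C to rt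
Reagents that add atoms: methanesulfonyl chloride (in 7), CS(Cl)(=O)=O; sodium methoxide, C[O-].[Na+]
Why: Methoxide opens the lactone and the released C2 alkoxide displaces the mesylate by intramolecular SN2 substitution (epoxide formation with inversion), which gives C1 the configuration of the target; with no α-hydrogen present, elimination to a butenolide cannot compete.

Step 5
Reactants: 8 methyl (R)-2-methyl-2-[(R)-oxiran-2-yl]pent-4-enoate; 3 2-isopropyl-1,3-dithiane
Product: 9 methyl (R)-2-[(S)-1-hydroxy-2-(2-isopropyl-1,3-dithian-2-yl)ethyl]-2-methylpent-4-enoate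
Conditions: 3, t-BuLi, THF/DMPU, −78 °C; then 8, −78 to 0 °C
Reagents that add atoms: none
Why: Corey–Seebach dithiane alkylation: the lithiated dithiane should open the terminal epoxide at its CH2 carbon while the α-quaternary, non-enolisable ester is spared, and no stereocentre is touched.

Step 6
Reactants: 9 methyl (R)-2-[(S)-1-hydroxy-2-(2-isopropyl-1,3-dithian-2-yl)ethyl]-2-methylpent-4-enoate
Product: 10 (R)-2-[(S)-1-hydroxy-2-(2-isopropyl-1,3-dithian-2-yl)ethyl]-2-methylpent-4-enal
Conditions: i-Bu2AlH (2.5 equiv), CH2Cl2, −78 °C; aqueous work-up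
Reagents that add atoms: none
Why: Partial ester reduction with i-Bu2AlH should stop at the aldehyde because the neighbouring aluminium alkoxide chelates the tetrahedral intermediate of this hindered neopentyl ester until work-up.

Step 7
Reactants: 10 (R)-2-[(S)-1-hydroxy-2-(2-isopropyl-1,3-dithian-2-yl)ethyl]-2-methylpent-4-enal
Product: 11 (5S,6S)-5-allyl-6-[(2-isopropyl-1,3-dithian-2-yl)methyl]-5-methyl-5,6-dihydro-2H-pyran-2-one
Conditions: Ph3P=C=C=O, toluene, 90 °C
Reagents that add atoms: ketenylidenetriphenylphosphorane, O=C=C=P(c1ccccc1)(c1ccccc1)c1ccccc1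
Why: Tandem O-acylation and intramolecular Wittig olefination: the hydroxyl adds to the cumulated ylide and the resulting acyl ylide condenses with the aldehyde, which can only give the ring (cis) alkene of the δ-lactone.

Step 8
Reactants: 11 (5S,6S)-5-allyl-6-[(2-isopropyl-1,3-dithian-2-yl)methyl]-5-methyl-5,6-dihydro-2H-pyran-2-one
Product: 12 (5S,6S)-5-allyl-5-methyl-6-(3-methyl-2-oxobutyl)-5,6-dihydro-2H-pyran-2-one
Conditions: PhI(O2CCF3)2, MeCN/H2O (9:1), 0 °C
Reagents that add atoms: water, O
Why: Oxidative dithiane hydrolysis with a hypervalent iodine reagent unmasks the isopropyl ketone under mildly acidic conditions that should neither eliminate the β-acyloxy group nor touch the alkenes.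

Step 9
Reactants: 12 (5S,6S)-5-allyl-5-methyl-6-(3-methyl-2-oxobutyl)-5,6-dihydro-2H-pyran-2-one
Product: 13 (1S,5S,6R,8S)-8-allyl-6-hydroxy-6-isopropyl-8-methyl-2-oxabicyclo[3.2.1]octan-3-one
Conditions: SmI2 (2.5 equiv), HMPA, t-BuOH (2 equiv), THF, −78 to 0 °C
Reagents that add atoms: none
Why: SmI2 transfers one electron to the C3 ketone and the samarium ketyl adds to C4, the β-carbon of the unsaturated lactone, after which a second electron and t-BuOH convert the α-lactone radical via the samarium enolate into the C5 methylene; the closest known reaction type is the SmI2-mediated ketyl–olefin (ketone/α,β-unsaturated ester) reductive cyclisation. The cyclopentane C10–C1–C2–C3–C4 closes 5-exo-trig across the lactone ring and gives the bridged 2-oxabicyclo[3.2.1]octan-3-one. C4 is controlled by the tether: the two-atom C2–C3 arm on C1 can reach C4 only on the lactone face that carries it, so O1 and C5 must end cis on the new ring and C5 trans to C9. C3 is controlled by the anti transition state usual for ketyl–olefin cyclisations: the bulky, negatively charged samarium-bound oxygen points away from the C4=C5–C6=O unit (exo), which places the isopropyl group endo and the hydroxyl cis to H4, and a wrongly oriented alkoxide would reveal itself by translactonisation. The step needs attack at C4 rather than at C5 or at the allyl group (6-exo), which the polarity match of the nucleophilic ketyl with the electrophilic β-carbon and the unactivated nature of the allyl alkene should secure.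

Step 10
Reactants: 13 (1S,5S,6R,8S)-8-allyl-6-hydroxy-6-isopropyl-8-methyl-2-oxabicyclo[3.2.1]octan-3-one
Product: 14 (1S,4S,5R,6R,8S)-8-allyl-4,6-dihydroxy-6-isopropyl-8-methyl-2-oxabicyclo[3.2.1]octan-3-one
Conditions: KN(SiMe3)2 (2.3 equiv), 2-(phenylsulfonyl)-3-phenyloxaziridine, THF, −78 °C
Reagents that add atoms: 2-(phenylsulfonyl)-3-phenyloxaziridine, O=S(=O)(N1OC1c1ccccc1)c1ccccc1
Why: Davis oxidation of the lactone enolate (C5 is the only enolisable position) should occur on the exo face, away from the C2–C3 bridge whose endo isopropyl group covers the other face, so the C5 hydroxyl comes out cis to H4 as in the target.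

Step 11
Reactants: 14 (1S,4S,5R,6R,8S)-8-allyl-4,6-dihydroxy-6-isopropyl-8-methyl-2-oxabicyclo[3.2.1]octan-3-one
Product: 15 C5 triethylsilyl ether of 14
Conditions: Et3SiCl, imidazole, DMAP (cat.), DMF, rt
Reagents that add atoms: chlorotriethylsilane, CC[Si](Cl)(CC)CC
Why: Silyl ether formation should protect the secondary C5 alcohol selectively, the tertiary C3 hydroxyl being too hindered for the silyl chloride.

Step 12
Reactants: 15 C5 triethylsilyl ether of 14
Product: 17 C8 aldehyde (allyl group of 15 shortened to CH2–CHO), via ozonide 16 (not isolated)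
Conditions: O3, CH2Cl2, −78 °C; then PPh3, −78 °C to rt
Reagents that add atoms: ozone, [O-][O+]=O
Why: Ozonolysis with reductive work-up cleaves the only alkene and turns the allyl group into the C9H2–C8HO unit without creating a stereocentre.

Step 13
Reactants: 17 C8 aldehyde
Product: 18 C8 2-propenyl carbinol (CH2–CH(OH)–C(CH3)=CH2 on C10; C8 epimers)
Conditions: 2-bromopropene, CrCl2 (4 equiv), NiCl2 (cat.), DMF, rt
Reagents that add atoms: 2-bromopropene, CC(Br)=C
Why: Nozaki–Hiyama–Kishi coupling adds the alkenylchromium species only to the aldehyde (lactone, silyl ether and free tertiary alcohol are tolerated); the new C8 centre is an epimer mixture that is oxidised away in step 17.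

Step 14
Reactants: 18 C8 2-propenyl carbinol
Product: 19 lactol (C6 hemiacetal of 18)
Conditions: i-Bu2AlH (3.5 equiv), CH2Cl2, −78 °C
Reagents that add atoms: none
Why: Low-temperature i-Bu2AlH reduction of a lactone should stop at the lactol (stable aluminate), which brings C6 to the aldehyde oxidation level.

Step 15
Reactants: 19 lactol
Product: 20 ring-opened diene triol (C5–CH=CH2, free C1–OH, C5–OSiEt3)
Conditions: Ph3PCH3Br, KOt-Bu, THF, 0 to 50 °C
Reagents that add atoms: methylenetriphenylphosphorane (from methyltriphenylphosphonium bromide), C=P(c1ccccc1)(c1ccccc1)c1ccccc1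
Why: Wittig methylenation of the lactol through its open hydroxy-aldehyde form gives the C6 vinyl group and frees the C1 hydroxyl, which removes the temporary ring.

Step 16
Reactants: 20 ring-opened diene triol
Product: 21 trans-fused hydroazulene triol (C6=C7, C8–OH epimers, C5–OSiEt3)
Conditions: second-generation Hoveyda–Grubbs catalyst (10 mol %), toluene, 80 °C
Reagents that add atoms: none
Why: Ring-closing metathesis of the vinyl and 2-propenyl groups should form the trisubstituted C6=C7 alkene and the seven-membered ring, which is necessarily trans-fused because the C5 and C9 arms are trans on the cyclopentane.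

Step 17
Reactants: 21 trans-fused hydroazulene triol
Product: 22 C8 enone (C1–OH, C3–OH, C5–OSiEt3)
Conditions: MnO2, CH2Cl2, rt
Reagents that add atoms: none
Why: MnO2 oxidation is selective for the allylic C8 alcohol (both epimers) and should leave the non-allylic C1 and tertiary C3 hydroxyls untouched.

Step 18
Reactants: 22 C8 enone
Product: 23 (1S,3R,3aR,4R,8aS)-3-hydroxy-3-isopropyl-6,8a-dimethyl-7-oxo-4-(triethylsilyloxy)-1,2,3,3a,4,7,8,8a-octahydroazulen-1-yl acetate
Conditions: Ac2O, pyridine, DMAP (cat.), rt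
Reagents that add atoms: acetic anhydride, CC(=O)OC(C)=O
Why: DMAP-catalysed acetylation should esterify the only free secondary alcohol (C1), the tertiary C3 hydroxyl being inert under these conditions.

Step 19
Reactants: 23 C1 acetate, C5 triethylsilyl ether
Product: 24 (1S,3R,3aR,4R,8aS)-3,4-dihydroxy-3-isopropyl-6,8a-dimethyl-7-oxo-1,2,3,3a,4,7,8,8a-octahydroazulen-1-yl acetate
Conditions: HF·pyridine, THF/pyridine, 0 °C
Reagents that add atoms: none
Why: Fluoride-mediated desilylation under buffered acidic conditions should free the C5 alcohol without acetate migration or elimination of the γ-oxygenated enone.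

Step 20
Reactants: 24 C1 acetate, C5 alcohol; 25 4-acetoxybenzoyl chloride
Product: 26 (1S,3R,3aR,4R,8aS)-1-acetoxy-3-hydroxy-3-isopropyl-6,8a-dimethyl-7-oxo-1,2,3,3a,4,7,8,8a-octahydroazulen-4-yl 4-acetoxybenzoate
Conditions: pyridine, DMAP (cat.), CH2Cl2, 0 °C to rt
Reagents that add atoms: none
Why: DMAP-catalysed acylation with the acid chloride should esterify the secondary allylic C5 alcohol with retention of configuration while the tertiary alcohol stays free.

Step 21
Reactants: 26 phenol acetate of the target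
Product: 27 (1S,3R,3aR,4R,8aS)-1-acetoxy-3-hydroxy-3-isopropyl-6,8a-dimethyl-7-oxo-1,2,3,3a,4,7,8,8a-octahydroazulen-4-yl 4-hydroxybenzoate (target)
Conditions: NH4OAc, MeOH/H2O (4:1), rt
Reagents that add atoms: none
Why: Chemoselective transesterification: the aryl acetate (phenoxide leaving group) should be cleaved under these near-neutral conditions much faster than the alkyl acetate or the aryl carboxylate, and no base-induced elimination is expected.

**Compound list**

1 | isobutyraldehyde | CC(C)C=O | starting material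
2 | propane-1,3-dithiol | SCCCS | starting material
3 | 2-isopropyl-1,3-dithiane | CC(C)C1SCCCS1 | intermediate
4 | (S)-3-hydroxy-γ-butyrolactone [(S)-4-hydroxydihydrofuran-2(3H)-one] | O=C1C[C@H](O)CO1 | starting material
5 | (3S,4S)-3-allyl-4-hydroxydihydrofuran-2(3H)-one (allyl trans to OH) | C=CC[C@H]1[C@H](O)COC1=O | intermediate
6 | (3R,4S)-3-allyl-4-hydroxy-3-methyldihydrofuran-2(3H)-one (methyl trans to OH) | C=CC[C@]1(C)[C@H](O)COC1=O | intermediate
7 | (3R,4S)-3-allyl-3-methyl-4-(methylsulfonyloxy)dihydrofuran-2(3H)-one | C=CC[C@]1(C)[C@H](OS(C)(=O)=O)COC1=O | intermediate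
8 | methyl (R)-2-methyl-2-[(R)-oxiran-2-yl]pent-4-enoate | C=CC[C@@](C)(C(=O)OC)[C@@H]1CO1 | intermediate
9 | methyl (R)-2-[(S)-1-hydroxy-2-(2-isopropyl-1,3-dithian-2-yl)ethyl]-2-methylpent-4-enoate | C=CC[C@@](C)(C(=O)OC)[C@@H](O)CC1(C(C)C)SCCCS1 | intermediate
10 | (R)-2-[(S)-1-hydroxy-2-(2-isopropyl-1,3-dithian-2-yl)ethyl]-2-methylpent-4-enal | C=CC[C@@](C)(C=O)[C@@H](O)CC1(C(C)C)SCCCS1 | intermediate
11 | (5S,6S)-5-allyl-6-[(2-isopropyl-1,3-dithian-2-yl)methyl]-5-methyl-5,6-dihydro-2H-pyran-2-one | O=C1C=C[C@](C)(CC=C)[C@H](CC2(C(C)C)SCCCS2)O1 | intermediate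
12 | (5S,6S)-5-allyl-5-methyl-6-(3-methyl-2-oxobutyl)-5,6-dihydro-2H-pyran-2-one | O=C1C=C[C@](C)(CC=C)[C@H](CC(=O)C(C)C)O1 | intermediate
13 | (1S,5S,6R,8S)-8-allyl-6-hydroxy-6-isopropyl-8-methyl-2-oxabicyclo[3.2.1]octan-3-one (lactone O1–C6(=O)–C5H2 bridges C1 and C4; C3–OH exo, i-Pr endo) | O=C1C[C@@H]2[C@](O)(C(C)C)C[C@H](O1)[C@@]2(C)CC=C | intermediate
14 | (1S,4S,5R,6R,8S)-8-allyl-4,6-dihydroxy-6-isopropyl-8-methyl-2-oxabicyclo[3.2.1]octan-3-one (C5–OH exo) | O=C1[C@@H](O)[C@@H]2[C@](O)(C(C)C)C[C@H](O1)[C@@]2(C)CC=C | intermediate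
15 | C5 triethylsilyl ether of 14 | O=C1[C@@H](O[Si](CC)(CC)CC)[C@@H]2[C@](O)(C(C)C)C[C@H](O1)[C@@]2(C)CC=C | intermediate
16 | ozonide (1,2,4-trioxolane) of the allyl group of 15 | O=C1[C@@H](O[Si](CC)(CC)CC)[C@@H]2[C@](O)(C(C)C)C[C@H](O1)[C@@]2(C)CC3OCOO3 | intermediate
17 | C8 aldehyde (C10–CH2–CHO), otherwise as 15 | O=C1[C@@H](O[Si](CC)(CC)CC)[C@@H]2[C@](O)(C(C)C)C[C@H](O1)[C@@]2(C)CC=O | intermediate
18 | C8 2-propenyl carbinol (C10–CH2–CH(OH)–C(CH3)=CH2, C8 epimers), otherwise as 15 | O=C1[C@@H](O[Si](CC)(CC)CC)[C@@H]2[C@](O)(C(C)C)C[C@H](O1)[C@@]2(C)CC(O)C(C)=C | intermediate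
19 | lactol of 18 (C6 hemiacetal, anomers) | OC1[C@@H](O[Si](CC)(CC)CC)[C@@H]2[C@](O)(C(C)C)C[C@H](O1)[C@@]2(C)CC(O)C(C)=C | intermediate
20 | cyclopentane with C1–OH (β), C3–OH (α) and i-Pr (β), C4–CH(OSiEt3)–CH=CH2 (β), C10–CH3 (β) and C10–CH2–CH(OH)–C(CH3)=CH2 (α) | C=C[C@@H](O[Si](CC)(CC)CC)[C@@H]1[C@](O)(C(C)C)C[C@H](O)[C@@]1(C)CC(O)C(C)=C | intermediate
21 | trans-fused hydroazulene: C1–OH, C3–OH, C5–OSiEt3, C6=C7(CH3), C8–OH (epimers) | O[C@H]1C[C@@](O)(C(C)C)[C@H]2[C@H](O[Si](CC)(CC)CC)C=C(C)C(O)C[C@]12C | intermediate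
22 | C8 enone: C1–OH, C3–OH, C5–OSiEt3 (C1-deacetyl analogue of 23) | O[C@H]1C[C@@](O)(C(C)C)[C@H]2[C@H](O[Si](CC)(CC)CC)C=C(C)C(=O)C[C@]12C | intermediate
23 | (1S,3R,3aR,4R,8aS)-3-hydroxy-3-isopropyl-6,8a-dimethyl-7-oxo-4-(triethylsilyloxy)-1,2,3,3a,4,7,8,8a-octahydroazulen-1-yl acetate | CC(=O)O[C@H]1C[C@@](O)(C(C)C)[C@H]2[C@H](O[Si](CC)(CC)CC)C=C(C)C(=O)C[C@]12C | intermediate
24 | (1S,3R,3aR,4R,8aS)-3,4-dihydroxy-3-isopropyl-6,8a-dimethyl-7-oxo-1,2,3,3a,4,7,8,8a-octahydroazulen-1-yl acetate | CC(=O)O[C@H]1C[C@@](O)(C(C)C)[C@H]2[C@H](O)C=C(C)C(=O)C[C@]12C | intermediate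
25 | 4-acetoxybenzoyl chloride | CC(=O)Oc1ccc(cc1)C(Cl)=O | starting material
26 | (1S,3R,3aR,4R,8aS)-1-acetoxy-3-hydroxy-3-isopropyl-6,8a-dimethyl-7-oxo-1,2,3,3a,4,7,8,8a-octahydroazulen-4-yl 4-acetoxybenzoate | CC(=O)O[C@H]1C[C@@](O)(C(C)C)[C@H]2[C@H](OC(=O)c3ccc(OC(C)=O)cc3)C=C(C)C(=O)C[C@]12C | intermediate
27 | (1S,3R,3aR,4R,8aS)-1-acetoxy-3-hydroxy-3-isopropyl-6,8a-dimethyl-7-oxo-1,2,3,3a,4,7,8,8a-octahydroazulen-4-yl 4-hydroxybenzoate | CC(=O)O[C@H]1C[C@@](O)(C(C)C)[C@H]2[C@H](OC(=O)c3ccc(O)cc3)C=C(C)C(=O)C[C@]12C | target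

**Step count and risks**

Total step count: 21. Longest linear sequence: 20 steps (steps 2–21, from 4 to 27); step 1 is a one-step branch that joins at step 5.

Steps most likely to fail:

1. Step 9 (key ring closure). What may go wrong: two-electron reduction of the unsaturated lactone or pinacol coupling before the ketyl reaches C4, or loss of control at C3 if the samarium alkoxide turns endo. The fallback generates the C3 radical without a dissolving-metal reductant and sets out from 12. Ketone 12 is converted (t-BuMe2SiOTf, Et3N, CH2Cl2, −78 °C) into the tert-butyldimethylsilyl enol ether F1. Iron-hydride hydrogen-atom transfer (Fe(acac)3, PhSiH3, EtOH/ethylene glycol, 60 °C; the electron-rich enol ether is the preferred hydrogen acceptor) should then give the same tertiary α-silyloxy radical at C3. 5-exo Giese addition to C4 and reduction would give the C3 silyl ether of the bicyclic lactone F2. HF·pyridine then returns the route at 13.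

2. Step 10 (C5 hydroxylation). What may go wrong: poor facial selectivity of the enolate oxidation (attack from the side of the C2–C3 bridge), or aldol-type capture of the enolate by the sulfonimine by-product. The fallback sets out from 13 and corrects the centre by substitution with inversion instead of relying on face selection. The C5-epimeric alcohol F3, formed from 13 under the conditions of step 10, is converted (Tf2O, pyridine, CH2Cl2, −20 °C) into the triflate F4. SN2 displacement with Bu4NNO2 (DMF, rt) gives the inverted nitrite ester F5, which hydrolyses on aqueous work-up and returns the route at 14.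

3. Step 16 (ring-closing metathesis). What may go wrong: sluggish closure between the hindered allylic-ether vinyl group and the 1,1-disubstituted alkene, with competing intermolecular metathesis or catalyst decomposition. The fallback sets out from 15 and closes the seven-membered ring at C7–C8 instead of C6=C7. Reduction (i-Bu2AlH, CH2Cl2, −78 °C) gives the lactol F6. Stork–Zhao iodo-olefination ((1-iodoethyl)triphenylphosphonium iodide, NaN(SiMe3)2, THF, −78 °C) gives the (Z)-vinyl iodide F7. Ozonolysis of the allyl group (O3, CH2Cl2, −78 °C; then PPh3), via the ozonide F8, gives the iodo-aldehyde F9. An intramolecular Nozaki–Hiyama–Kishi reaction (CrCl2, NiCl2 cat., DMSO, high dilution) then forms the C7–C8 bond and returns the route at 21.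

Further compounds

F1 | step 9 | tert-butyldimethylsilyl enol ether of 12 (C2=C3 isomer, geometry not defined) | O=C1C=C[C@](C)(CC=C)[C@H](C=C(O[Si](C)(C)C(C)(C)C)C(C)C)O1
F2 | step 9 | C3 tert-butyldimethylsilyl ether of 13 | O=C1C[C@@H]2[C@](O[Si](C)(C)C(C)(C)C)(C(C)C)C[C@H](O1)[C@@]2(C)CC=C
F3 | step 10 | C5 epimer of 14 (C5–OH endo) | O=C1[C@H](O)[C@@H]2[C@](O)(C(C)C)C[C@H](O1)[C@@]2(C)CC=C
F4 | step 10 | C5 trifluoromethanesulfonate of F3 | O=C1[C@H](OS(=O)(=O)C(F)(F)F)[C@@H]2[C@](O)(C(C)C)C[C@H](O1)[C@@]2(C)CC=C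
F5 | step 10 | C5 nitrite ester with the configuration of 14 | O=C1[C@@H](ON=O)[C@@H]2[C@](O)(C(C)C)C[C@H](O1)[C@@]2(C)CC=C
F6 | step 16 | lactol of 15 (C6 hemiacetal, allyl group intact) | OC1[C@@H](O[Si](CC)(CC)CC)[C@@H]2[C@](O)(C(C)C)C[C@H](O1)[C@@]2(C)CC=C
F7 | step 16 | ring-opened (Z)-vinyl iodide (C5–CH=C(I)CH3, free C1–OH, allyl on C10) | C/C(I)=C/[C@@H](O[Si](CC)(CC)CC)[C@@H]1[C@](O)(C(C)C)C[C@H](O)[C@@]1(C)CC=C
F8 | step 16 | ozonide of the allyl group of F7 | C/C(I)=C/[C@@H](O[Si](CC)(CC)CC)[C@@H]1[C@](O)(C(C)C)C[C@H](O)[C@@]1(C)CC2OCOO2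
F9 | step 16 | iodo-aldehyde (C10–CH2–CHO, (Z)-vinyl iodide on C5) | C/C(I)=C/[C@@H](O[Si](CC)(CC)CC)[C@@H]1[C@](O)(C(C)C)C[C@H](O)[C@@]1(C)CC=O
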